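# Two-directional cuprate route to CNP0330767.1 from a meso dimethyl core

## The problem

The target is a 2-methoxy-5-methyl-1,4-benzoquinone whose ring carbon C6 carries an unbranched chain C1'–C8' followed by four methyl-bearing stereocentres at C9', C11', C13' and C15' and an ethyl terminus C16'–C17'. No rings have to be joined; the work lies in building the chain and attaching it regioselectively at C6, between the C1 carbonyl and the C5 methyl group. The four centres are all-syn (9R,11R,13S,15S), are 1,3-related, and sit in a pure hydrocarbon segment, eight carbons from the ring. Nothing in the target can direct or report on them, so each must be set by a neighbouring centre or a reagent at a stage where a functional group is still present. The methoxyquinone is the only delicate part: it is electrophilic, easily reduced and base-sensitive, so it should be unveiled last, from a phenol. The enabling feature is a hidden local symmetry. The segment C8'–C16' has a mirror plane through C12', so C11'/C13' form a meso pair and C9'/C15' are mirror-related extensions of it. A meso 2,4-dimethyl-C5 unit, desymmetrised once, can therefore be grown in both directions by the same substrate-controlled reaction. The price of that symmetry is that the two chain ends (C7' towards the ring, C17' a methyl group) must be kept distinguishable throughout.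

## Retrosynthesis

**Quinone to phenol (30 ⇒ 29).** The C4–O bond is cut, taking quinone 30 back to phenol 29, whose para position C4 is unsubstituted. This keeps the fragile quinone out of every C–C bond-forming step. A protected hydroquinone would need an extra ring oxygen and a deprotection, whereas 29 has exactly the substitution pattern of commercial phenol 24. The forward reaction must oxidise para to the hydroxyl group, not ortho.

**Chain to ring (29 ⇒ 28 ⇒ 23 + 26).** The C1'–C2' bond is cut as an alkene (28), made from phosphonium salt 23 and aldehyde 26. The neighbouring cut, C6–C1', would need a halogen or metal at C6 of 24, and electrophilic substitution of 24 goes para to the hydroxyl group instead. Phenoxide-directed formylation can only reach C6, so 24 ⇒ 25 ⇒ 26 is regiochemically unambiguous. The alkene geometry is irrelevant, because one hydrogenation removes both the double bond and the benzyl ether.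

**Linker (23 ⇒ 22 ⇒ 19 + 20).** The C6'–C7' bond is cut. C7' is the carbon at which the stereo-bearing segment ends in an oxygenated group (tosylate 19). The five methylene groups C2'–C6' come from dihalide 20, whose bromide becomes Grignard reagent 21 and whose chloride is kept for the phosphonium salt. The forward sp3–sp3 coupling must substitute the tosylate without touching the chloride.

**End-group adjustment (19 ⇒ 18 ⇒ 17 ⇒ 16 ⇒ 15).** No skeletal bond is cut. C17' (methyl) and C7' (tosylate) are traced back to the methyl and tert-butyl ester carbons of diester 15. The methyl ester is reduced alone (16) and activated (17). One hydride treatment then turns the tosylate into the C17' methyl group and the tert-butyl ester into the C7' alcohol (18). The forward sequence relies on a hydride reagent that discriminates the two esters.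

**Key disconnection (15 ⇒ 13).** The C9'–CH3 and C15'–CH3 bonds are cut together, leading to bis-enoate 13. Cutting the chain bonds one centre at a time (iterative growth, or one auxiliary cycle per centre) costs about three steps per stereocentre. Here two stereocentres and two skeletal bonds arise in one operation, and the problem shrinks from four centres to the meso pair C11'/C13'. The forward step must give 1,3-syn induction at both β-carbons.

**Arms (13 ⇒ 10 + 11; 10 ⇒ 9 ⇒ 8 ⇒ 4 + 6).** The sp3–sp2 bonds C9'–C10' and C14'–C15' are cut, so each arm is a three-carbon acrylate unit (6 and 11, both from acid 5) joined to an alkylzinc reagent (7, 12). Aldehyde olefination would first require a one-carbon homologation, since C10' and C14' must remain methylene groups, and would pass through epimerisable α-methyl aldehydes. The order in which 6 and 11 are attached decides which end becomes C17' and which C7'.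

**Core (4 ⇒ 3 ⇒ 2 ⇒ 1).** Iodide 4 comes from monoacetate 3, which comes from meso diol 2 by enzymatic differentiation of its two hydroxymethyl arms; 2 comes from meso anhydride 1. The relative configuration of C11'/C13' is bought, and the absolute configuration of all four centres traces back to this one desymmetrisation.

## Roads not taken

**Alternative 1:** The ring bonds C1–C6 and C4–C5 are cut, and the quinone ring is grown at the chain terminus. The alkenyllithium from alkenyl bromide A2 would add to the ketone-like carbonyl of 3-methoxycyclobut-3-ene-1,2-dione A3. Heating the adduct opens the four-membered ring to a dienylketene, which closes by 6π electrocyclisation to hydroquinone A1.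
- Merits: the positions of all four ring substituents follow from the construction, and A1 is one mild oxidation from the target. In regiochemical certainty of the oxygenation pattern this is better than a late phenol oxidation.
- Weak points: A2 is a trisubstituted bromoalkene at the end of the complete, stereochemically finished chain, so the most valuable intermediate must be lithiated. A3 has an unsubstituted vinylic position open to competing deprotonation and conjugate addition. The route says nothing about the four stereocentres.
- Comparison: the chosen plan buys the ring with its methyl and methoxy groups in place (24), fixes C6 by directed formylation, and uses the chain as an ylide rather than an organolithium. What it sets against the regiochemical certainty of Alternative 1 is the free para position of 29, which should direct the oxidation to C4.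

**Alternative 2:** The four bonds C15'–C16', C13'–C14', C11'–C12' and C9'–C10' are cut at once. Propene A6 would insert four times into an ethyl–zirconium bond on one enantiomer of ethylenebis(tetrahydroindenyl)zirconium dichloride, (EBTHI)ZrCl2, activated by methylaluminoxane (MeAlO)n, with chain transfer to diethylzinc A5. Oxidation of the C–Zn bond would give alcohol A4.
- Merits: in step economy this is clearly superior. Four stereocentres and the whole branched segment come from feedstocks in one pot, with catalytic chirality, where the chosen plan needs thirteen steps to reach the comparable alcohol 18.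
- Weak points: a chain-growth process gives a distribution of oligomers, from which exactly the tetramer must be isolated. The first insertion into the ethyl–metal bond, which sets C15', is the least enantioface-selective. Every stereo- or regio-error gives a hydrocarbon-like diastereomer of A4 that is very hard to remove. Chain transfer to zinc must also outcompete transfer to aluminium and β-hydride elimination.
- Comparison: the chosen plan sets against this a stepwise verifiable outcome. Two centres come with fixed relative configuration from a meso compound, the absolute sense comes from one enzymatic step, and the other two arise in a discrete, isolable diester.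

**Alternative 3:** The bonds C6–C1' and C5–CH3 are cut. The organocopper reagent made from the Grignard reagent of chain bromide A9 with CuBr·SMe2 and Me3SiCl would add to the unsubstituted β-carbon of quinone monoketal A8. The enolate, regenerated from its silyl ether, would be C-methylated in the same pot to give enone A7; ketal hydrolysis, aromatisation and oxidation would follow.
- Merits: chain and ring are joined directly at the quinone oxidation level, without olefination or hydrogenation. The endgame is as short as, or slightly shorter than, the one chosen here.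
- Weak points: the complete chain A9 must be converted into an organometallic and used with stoichiometric copper. The enolate alkylation next to the ketal carbon competes with O-methylation, over-alkylation and premature loss of methanol. The ketal is exposed to a silyl chloride. The chain stereocentres are again left unaddressed.
- Comparison: the chosen plan has the C5 methyl group already in 24 and needs only routine operations (Wittig, hydrogenation, phenol oxidation) at the end. This reliability at the stage where material is most valuable is what it sets against the shorter endgame of Alternative 3.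

Key step: step 10

## Route

Numbering: ring C1–C6 as in 2-methoxy-5-methyl-6-alkyl-1,4-benzoquinone; side chain C1' (on C6) to C17'.

Assumption: the lipase acetylates the hydroxymethyl arm on the S-configured carbon of diol 2, its usual preference for this diol, leaving the C14' arm free. Were the preference the opposite, esters 6 and 11 would simply be used in the reverse order.

Step 1
Reactants: 1 cis-3,5-dimethyloxane-2,6-dione (meso-2,4-dimethylglutaric anhydride)
Product: 2 (2R,4S)-2,4-dimethylpentane-1,5-diol (meso)
Conditions: LiAlH4, THF, 0 °C to reflux
Reagents that add atoms: none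
Why: Hydride reduction of a cyclic anhydride to the 1,5-diol; the carbonyl intermediates are reduced faster than they enolise, so the cis (meso) relationship of the two methyl groups is kept.

Step 2
Reactants: 2 (2R,4S)-2,4-dimethylpentane-1,5-diol
Product: 3 (2S,4R)-5-hydroxy-2,4-dimethylpentyl acetate
Conditions: lipase from Pseudomonas fluorescens, vinyl acetate, THF, rt
Reagents that add atoms: vinyl acetate, CC(=O)OC=C
Why: Lipase-catalysed irreversible transesterification differentiates the enantiotopic hydroxymethyl arms of a meso diol; the minor monoacetate is acetylated on to the diacetate faster than the major one, which raises the enantiomeric purity of 3. This step fixes the absolute configuration of C11' and C13'.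

Step 3
Reactants: 3 (2S,4R)-5-hydroxy-2,4-dimethylpentyl acetate
Product: 4 (2S,4R)-5-iodo-2,4-dimethylpentyl acetate
Conditions: I2, PPh3, imidazole, CH2Cl2, 0 °C to rt
Reagents that add atoms: iodine, II
Why: Garegg–Samuelsson iodination; the alkoxyphosphonium ion is displaced by iodide at a primary carbon, so no stereocentre is touched and the acetate is inert.

Step 4
Reactants: 5 (2E)-3-iodoprop-2-enoic acid
Product: 6 methyl (2E)-3-iodoprop-2-enoate
Conditions: MeOH, H2SO4 (cat.), reflux
Reagents that add atoms: methanol, CO
Why: Fischer esterification; acidic conditions avoid nucleophilic addition–elimination at the β-iodo carbon and keep the E geometry.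

Step 5
Reactants: 4 (2S,4R)-5-iodo-2,4-dimethylpentyl acetate; 6 methyl (2E)-3-iodoprop-2-enoate
Product: 8 methyl (2E,5S,7S)-8-acetoxy-5,7-dimethyloct-2-enoate, via alkylzinc iodide 7 (not isolated)
Conditions: Zn dust (activated with BrCH2CH2Br and Me3SiCl), THF, 35 °C; then 6, Pd(PPh3)4 (5 mol %), THF, rt
Reagents that add atoms: none
Why: Zinc inserts into the primary C–I bond to give an ester-tolerant alkylzinc iodide; Negishi sp3–sp2 coupling (oxidative addition of zerovalent palladium to the alkenyl iodide, transmetalation, reductive elimination) forms C14'–C15' with retention of the E geometry.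

Step 6
Reactants: 8 methyl (2E,5S,7S)-8-acetoxy-5,7-dimethyloct-2-enoate
Product: 9 methyl (2E,5S,7S)-8-hydroxy-5,7-dimethyloct-2-enoate
Conditions: K2CO3 (0.2 equiv), MeOH, 0 °C
Reagents that add atoms: none
Why: Base-catalysed methanolysis of the primary acetate; the methyl ester is degenerate towards methanolysis, and the low temperature and substoichiometric base keep methoxide conjugate addition and enoate deconjugation negligible.

Step 7
Reactants: 9 methyl (2E,5S,7S)-8-hydroxy-5,7-dimethyloct-2-enoate
Product: 10 methyl (2E,5S,7S)-8-iodo-5,7-dimethyloct-2-enoate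
Conditions: I2, PPh3, imidazole, CH2Cl2, 0 °C to rt
Reagents that add atoms: iodine, II
Why: Garegg–Samuelsson iodination at a primary carbon, as in step 3; the enoate does not react with the phosphonium species.

Step 8
Reactants: 5 (2E)-3-iodoprop-2-enoic acid
Product: 11 tert-butyl (2E)-3-iodoprop-2-enoate
Conditions: tert-butyl 2,2,2-trichloroacetimidate, BF3·OEt2 (cat.), CH2Cl2–cyclohexane, rt
Reagents that add atoms: tert-butyl 2,2,2-trichloroacetimidate, CC(C)(C)OC(=N)C(Cl)(Cl)Cl
Why: Acid-catalysed tert-butyl transfer from the imidate to the carboxylic acid; no nucleophilic base is present that could attack the β-iodo position.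

Step 9
Reactants: 10 methyl (2E,5S,7S)-8-iodo-5,7-dimethyloct-2-enoate; 11 tert-butyl (2E)-3-iodoprop-2-enoate
Product: 13 1-tert-butyl 11-methyl (2E,5S,7R,9E)-5,7-dimethylundeca-2,9-dienedioate, via alkylzinc iodide 12 (not isolated)
Conditions: Zn dust (activated with BrCH2CH2Br and Me3SiCl), THF, 35 °C; then 11, Pd(PPh3)4 (5 mol %), THF, rt
Reagents that add atoms: none
Why: Zinc insertion and Negishi sp3–sp2 coupling as in step 5, forming C9'–C10'; alkylzinc iodides do not add to enoates without copper, so the methyl enoate is carried through and both double bonds are E.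

Step 10
Reactants: 13 1-tert-butyl 11-methyl (2E,5S,7R,9E)-5,7-dimethylundeca-2,9-dienedioate
Product: 15 1-tert-butyl 11-methyl (3S,5S,7R,9R)-3,5,7,9-tetramethylundecanedioate, via bis(silyl ketene acetal) 14 (not isolated)
Conditions: Me2CuLi (from CuI and MeLi, excess), Me3SiCl, THF, −78 °C; aq NH4Cl–NH3
Reagents that add atoms: lithium dimethylcuprate, [Li+].C[Cu-]C
Why: Me2CuLi forms a copper–alkene π-complex with each (E)-enoate, Me3SiCl accelerates its collapse to a β-cuprio (formally trivalent copper) silyl ketene acetal, and reductive elimination makes the C9'–CH3 and C15'–CH3 bonds; work-up hydrolyses 14 to 15. The closest known reaction type is the Me3SiCl-promoted lithium dialkylcuprate addition to (E)-enoates that carry a δ-methyl stereocentre inside a syn-dimethyl array, known in its one-directional, iterative form and here run at both termini of one molecule. No ring closes. C9' (C3 of 15) is controlled by C11' and C15' (C9 of 15) by C13': each arm adopts the conformer free of syn-pentane interactions with the C11' and C13' methyl groups, so the chain covers one enoate face and the methyl group arrives on the other, syn to its 1,3-neighbour. Because the C11'/C13' pair is meso, the two arms are locally mirror images, and the same substrate bias gives the two opposite absolute configurations (3S and 9R) that one chiral reagent could not deliver together. The step needs 1,3-syn selectivity at both β-carbons and 1,4- rather than 1,2-addition; the first rests on the syn-dimethyl core, helped at the C7' end by the bulky tert-butyl ester, and the second on the soft cuprate at −78 °C, to which neither ester carbonyl responds. The methyl-ester arm is expected to be the less selective one, and minor diastereomers are to be removed at the stage of alcohol 16.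

Step 11
Reactants: 15 1-tert-butyl 11-methyl (3S,5S,7R,9R)-3,5,7,9-tetramethylundecanedioate
Product: 16 tert-butyl (3S,5S,7R,9R)-11-hydroxy-3,5,7,9-tetramethylundecanoate
Conditions: LiBH4, THF, MeOH (1 equiv), 0 °C to rt
Reagents that add atoms: none
Why: Chemoselective ester reduction; LiBH4 reduces the unhindered methyl ester while the sterically shielded tert-butyl ester is left, which turns the ester difference into a lasting difference between C17' and C7'.

Step 12
Reactants: 16 tert-butyl (3S,5S,7R,9R)-11-hydroxy-3,5,7,9-tetramethylundecanoate
Product: 17 tert-butyl (3S,5S,7R,9R)-3,5,7,9-tetramethyl-11-[(4-methylbenzenesulfonyl)oxy]undecanoate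
Conditions: TsCl, Et3N, DMAP (cat.), CH2Cl2, 0 °C to rt
Reagents that add atoms: 4-methylbenzenesulfonyl chloride, Cc1ccc(cc1)S(Cl)(=O)=O
Why: Sulfonylation of an unhindered primary alcohol; the tert-butyl ester is inert to these conditions.

Step 13
Reactants: 17 tert-butyl (3S,5S,7R,9R)-3,5,7,9-tetramethyl-11-[(4-methylbenzenesulfonyl)oxy]undecanoate
Product: 18 (3S,5S,7S,9S)-3,5,7,9-tetramethylundecan-1-ol
Conditions: LiAlH4 (excess), THF, 0 °C to 60 °C
Reagents that add atoms: none
Why: One hydride reagent does two jobs: SN2 displacement of the primary tosylate gives the C17' methyl group, and reduction of the tert-butyl ester gives the C7' alcohol. No stereocentre is involved; the descriptors change only because the substituent priorities change.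

Step 14
Reactants: 18 (3S,5S,7S,9S)-3,5,7,9-tetramethylundecan-1-ol
Product: 19 (3S,5S,7S,9S)-3,5,7,9-tetramethylundecyl 4-methylbenzenesulfonate
Conditions: TsCl, Et3N, DMAP (cat.), CH2Cl2, 0 °C to rt
Reagents that add atoms: 4-methylbenzenesulfonyl chloride, Cc1ccc(cc1)S(Cl)(=O)=O
Why: Sulfonylation of a primary alcohol to give the electrophile for chain extension at C7'.

Step 15
Reactants: 19 (3S,5S,7S,9S)-3,5,7,9-tetramethylundecyl 4-methylbenzenesulfonate; 20 1-bromo-5-chloropentane
Product: 22 (8R,10R,12S,14S)-1-chloro-8,10,12,14-tetramethylhexadecane, via Grignard reagent 21 (not isolated)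
Conditions: 20, Mg turnings, THF, rt; then 19, Li2CuCl4 (5 mol %), THF, −78 °C to rt
Reagents that add atoms: none
Why: Magnesium inserts into the C–Br bond while the C–Cl bond stays intact; copper-catalysed sp3–sp3 cross-coupling of a primary alkyl Grignard reagent with a primary tosylate forms C6'–C7', and the alkyl chloride does not react under these conditions.

Step 16
Reactants: 22 (8R,10R,12S,14S)-1-chloro-8,10,12,14-tetramethylhexadecane
Product: 23 triphenyl[(8R,10R,12S,14S)-8,10,12,14-tetramethylhexadecyl]phosphonium iodide
Conditions: NaI, PPh3, MeCN, reflux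
Reagents that add atoms: triphenylphosphine, c1ccc(cc1)P(c1ccccc1)c1ccccc1; sodium iodide, [Na+].[I-]
Why: Finkelstein exchange in the flask turns the primary chloride into the iodide, which quaternises PPh3 by SN2.

Step 17
Reactants: 24 2-methoxy-5-methylphenol
Product: 25 2-hydroxy-3-methoxy-6-methylbenzaldehyde
Conditions: MgCl2, Et3N, (CH2O)n, MeCN, reflux
Reagents that add atoms: formaldehyde (as paraformaldehyde), C=O
Why: Casnati–Skattebøl ortho-formylation; the magnesium phenoxide delivers formaldehyde through a six-membered transition state to the only free ortho position (C6, between the hydroxyl and methyl groups), and a second formaldehyde oxidises the benzylic alkoxide to the aldehyde.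

Step 18
Reactants: 25 2-hydroxy-3-methoxy-6-methylbenzaldehyde
Product: 26 2-(benzyloxy)-3-methoxy-6-methylbenzaldehyde
Conditions: BnBr, K2CO3, DMF, rt
Reagents that add atoms: benzyl bromide, BrCc1ccccc1
Why: Williamson etherification of the phenoxide; the benzyl group keeps the phenol from quenching the ylide and is removed later without an extra step.

Step 19
Reactants: 23 triphenyl[(8R,10R,12S,14S)-8,10,12,14-tetramethylhexadecyl]phosphonium iodide; 26 2-(benzyloxy)-3-methoxy-6-methylbenzaldehyde
Product: 28 2-(benzyloxy)-1-methoxy-4-methyl-3-[(1Z,9R,11R,13S,15S)-9,11,13,15-tetramethylheptadec-1-en-1-yl]benzene (Z expected to predominate; geometry irrelevant), via phosphonium ylide 27 (not isolated)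
Conditions: NaN(SiMe3)2, THF, −78 °C; then 26, −78 °C to rt
Reagents that add atoms: none
Why: Wittig olefination with a non-stabilised ylide forms C1'=C2'; aromatic aldehydes with two ortho substituents still react with such ylides, and both alkene isomers converge in the next step.

Step 20
Reactants: 28 2-(benzyloxy)-1-methoxy-4-methyl-3-[(1Z,9R,11R,13S,15S)-9,11,13,15-tetramethylheptadec-1-en-1-yl]benzene
Product: 29 2-methoxy-5-methyl-6-[(9R,11R,13S,15S)-9,11,13,15-tetramethylheptadecyl]phenol
Conditions: H2 (1 atm), 10% Pd/C, EtOAc–EtOH, rt
Reagents that add atoms: none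
Why: Heterogeneous hydrogenation saturates the styrene-type double bond and hydrogenolyses the benzyl ether in one operation; the remote stereocentres are not allylic and cannot be affected.

Step 21
Reactants: 29 2-methoxy-5-methyl-6-[(9R,11R,13S,15S)-9,11,13,15-tetramethylheptadecyl]phenol
Product: 30 2-methoxy-5-methyl-6-[(9R,11R,13S,15S)-9,11,13,15-tetramethylheptadecyl]cyclohexa-2,5-diene-1,4-dione (CNP0330767.1)
Conditions: (KSO3)2NO, KH2PO4, H2O–CH2Cl2, Bu4NHSO4 (cat.), rt
Reagents that add atoms: potassium nitrosodisulfonate, [K+].[K+].[O]N(S(=O)(=O)[O-])S(=O)(=O)[O-]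
Why: Teuber oxidation; the phenoxyl radical is trapped at the free para position C4 by a second nitrosodisulfonate radical, and loss of imidodisulfonate gives the para-quinone under near-neutral conditions that the methoxyquinone tolerates.

## Compound list

1 | cis-3,5-dimethyloxane-2,6-dione (meso-2,4-dimethylglutaric anhydride) | C[C@H]1C[C@@H](C)C(=O)OC1=O | starting material
2 | (2R,4S)-2,4-dimethylpentane-1,5-diol (meso) | OC[C@H](C)C[C@H](C)CO | intermediate
3 | (2S,4R)-5-hydroxy-2,4-dimethylpentyl acetate | OC[C@H](C)C[C@H](C)COC(C)=O | intermediate
4 | (2S,4R)-5-iodo-2,4-dimethylpentyl acetate | IC[C@H](C)C[C@H](C)COC(C)=O | intermediate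
5 | (2E)-3-iodoprop-2-enoic acid | OC(=O)/C=C/I | starting material
6 | methyl (2E)-3-iodoprop-2-enoate | COC(=O)/C=C/I | intermediate
7 | [(2R,4S)-5-acetoxy-2,4-dimethylpentyl]zinc iodide | I[Zn]C[C@H](C)C[C@H](C)COC(C)=O | intermediate
8 | methyl (2E,5S,7S)-8-acetoxy-5,7-dimethyloct-2-enoate | COC(=O)/C=C/C[C@H](C)C[C@H](C)COC(C)=O | intermediate
9 | methyl (2E,5S,7S)-8-hydroxy-5,7-dimethyloct-2-enoate | COC(=O)/C=C/C[C@H](C)C[C@H](C)CO | intermediate
10 | methyl (2E,5S,7S)-8-iodo-5,7-dimethyloct-2-enoate | COC(=O)/C=C/C[C@H](C)C[C@H](C)CI | intermediate
11 | tert-butyl (2E)-3-iodoprop-2-enoate | CC(C)(C)OC(=O)/C=C/I | intermediate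
12 | [(2S,4S,6E)-8-methoxy-2,4-dimethyl-8-oxooct-6-en-1-yl]zinc iodide | COC(=O)/C=C/C[C@H](C)C[C@H](C)C[Zn]I | intermediate
13 | 1-tert-butyl 11-methyl (2E,5S,7R,9E)-5,7-dimethylundeca-2,9-dienedioate | COC(=O)/C=C/C[C@H](C)C[C@H](C)C/C=C/C(=O)OC(C)(C)C | intermediate
14 | (3S,5S,7R,9R)-1-tert-butoxy-11-methoxy-3,5,7,9-tetramethyl-1,11-bis[(trimethylsilyl)oxy]undeca-1,10-diene (enol ether geometry not defined) | COC(O[Si](C)(C)C)=C[C@H](C)C[C@H](C)C[C@H](C)C[C@H](C)C=C(OC(C)(C)C)O[Si](C)(C)C | intermediate
15 | 1-tert-butyl 11-methyl (3S,5S,7R,9R)-3,5,7,9-tetramethylundecanedioate | COC(=O)C[C@H](C)C[C@H](C)C[C@H](C)C[C@H](C)CC(=O)OC(C)(C)C | intermediate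
16 | tert-butyl (3S,5S,7R,9R)-11-hydroxy-3,5,7,9-tetramethylundecanoate | OCC[C@H](C)C[C@H](C)C[C@H](C)C[C@H](C)CC(=O)OC(C)(C)C | intermediate
17 | tert-butyl (3S,5S,7R,9R)-3,5,7,9-tetramethyl-11-[(4-methylbenzenesulfonyl)oxy]undecanoate | Cc1ccc(cc1)S(=O)(=O)OCC[C@H](C)C[C@H](C)C[C@H](C)C[C@H](C)CC(=O)OC(C)(C)C | intermediate
18 | (3S,5S,7S,9S)-3,5,7,9-tetramethylundecan-1-ol | CC[C@H](C)C[C@H](C)C[C@H](C)C[C@H](C)CCO | intermediate
19 | (3S,5S,7S,9S)-3,5,7,9-tetramethylundecyl 4-methylbenzenesulfonate | CC[C@H](C)C[C@H](C)C[C@H](C)C[C@H](C)CCOS(=O)(=O)c1ccc(C)cc1 | intermediate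
20 | 1-bromo-5-chloropentane | ClCCCCCBr | starting material
21 | (5-chloropentyl)magnesium bromide | ClCCCCC[Mg]Br | intermediate
22 | (8R,10R,12S,14S)-1-chloro-8,10,12,14-tetramethylhexadecane | CC[C@H](C)C[C@H](C)C[C@H](C)C[C@H](C)CCCCCCCCl | intermediate
23 | triphenyl[(8R,10R,12S,14S)-8,10,12,14-tetramethylhexadecyl]phosphonium iodide | CC[C@H](C)C[C@H](C)C[C@H](C)C[C@H](C)CCCCCCC[P+](c1ccccc1)(c1ccccc1)c1ccccc1.[I-] | intermediate
24 | 2-methoxy-5-methylphenol | COc1ccc(C)cc1O | starting material
25 | 2-hydroxy-3-methoxy-6-methylbenzaldehyde | COc1ccc(C)c(C=O)c1O | intermediate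
26 | 2-(benzyloxy)-3-methoxy-6-methylbenzaldehyde | COc1ccc(C)c(C=O)c1OCc1ccccc1 | intermediate
27 | triphenyl[(8R,10R,12S,14S)-8,10,12,14-tetramethylhexadecylidene]phosphorane | CC[C@H](C)C[C@H](C)C[C@H](C)C[C@H](C)CCCCCCC=P(c1ccccc1)(c1ccccc1)c1ccccc1 | intermediate
28 | 2-(benzyloxy)-1-methoxy-4-methyl-3-[(1Z,9R,11R,13S,15S)-9,11,13,15-tetramethylheptadec-1-en-1-yl]benzene | CC[C@H](C)C[C@H](C)C[C@H](C)C[C@H](C)CCCCCC/C=C\c1c(C)ccc(OC)c1OCc1ccccc1 | intermediate
29 | 2-methoxy-5-methyl-6-[(9R,11R,13S,15S)-9,11,13,15-tetramethylheptadecyl]phenol | CC[C@H](C)C[C@H](C)C[C@H](C)C[C@H](C)CCCCCCCCc1c(C)ccc(OC)c1O | intermediate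
30 | 2-methoxy-5-methyl-6-[(9R,11R,13S,15S)-9,11,13,15-tetramethylheptadecyl]cyclohexa-2,5-diene-1,4-dione | CC[C@H](C)C[C@H](C)C[C@H](C)C[C@H](C)CCCCCCCCC1=C(C)C(=O)C=C(OC)C1=O | target

## Step count and least certain steps

Total: 21 steps. Longest linear sequence: 17 steps (1, 2, 3, 5, 6, 7, 9, 10, 11, 12, 13, 14, 15, 16, 19, 20, 21, from anhydride 1). Steps 4 and 8 (from acid 5) and steps 17 and 18 (from phenol 24) are side branches.

**Step 10 (key step).** The most likely failure is poor facial selectivity at one terminus, most probably the methyl-enoate arm that sets C15'. Its ester is small, and the induction comes only from the remote syn-dimethyl pair. This would give diastereomers that are hard to separate, and incomplete addition at the second enoate would add to the problem. The fallback separates the two additions in time and puts the weaker terminus under catalyst control. It sets out from 8. Copper-catalysed addition of MeMgBr with CuI and the enantiomer of Tol-BINAP whose facial preference reinforces that of the substrate should give methyl (3R,5S,7S)-8-acetoxy-3,5,7-trimethyloctanoate F1. Methanolysis with K2CO3 gives methyl (3R,5S,7S)-8-hydroxy-3,5,7-trimethyloctanoate F2; any acetate lost to the Grignard reagent merely anticipates this step. Iodination with I2, PPh3 and imidazole gives methyl (3R,5S,7S)-8-iodo-3,5,7-trimethyloctanoate F3. Zinc insertion to [(2S,4S,6R)-8-methoxy-2,4,6-trimethyl-8-oxooctyl]zinc iodide F4 and Pd(PPh3)4-catalysed coupling with 11 give 1-tert-butyl 11-methyl (2E,5S,7R,9R)-5,7,9-trimethylundec-2-enedioate F5. A single-ended Me2CuLi/Me3SiCl addition to this tert-butyl enoate, now guided by three syn methyl groups, passes through methyl (3R,5R,7S,9S)-11-tert-butoxy-3,5,7,9-tetramethyl-11-[(trimethylsilyl)oxy]undec-10-enoate F6. Its hydrolysis returns the route at 15.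

**Step 9.** The alkylzinc reagent is formed here five carbons away from an enoate. The carbon radical on the zinc surface may cyclise onto the enoate (6-exo), or the alkylpalladium intermediate may undergo β-hydride elimination before it couples. The fallback keeps the C14' arm as a plain vinyl group until both arms are attached. It sets out from 4, through zinc reagent 7. Pd(PPh3)4-catalysed coupling of 7 with vinyl bromide gives (2S,4S)-2,4-dimethylhept-6-en-1-yl acetate F7. Methanolysis gives (2S,4S)-2,4-dimethylhept-6-en-1-ol F8, and iodination gives (4S,6S)-7-iodo-4,6-dimethylhept-1-ene F9. Zinc insertion to [(2S,4S)-2,4-dimethylhept-6-en-1-yl]zinc iodide F10 and coupling with 11 give tert-butyl (2E,5S,7S)-5,7-dimethyldeca-2,9-dienoate F11. Cross-metathesis of the terminal alkene with methyl acrylate, using second-generation Grubbs catalyst (H2IMes)(PCy3)Cl2Ru=CHPh, returns the route at 13; the electron-poor disubstituted tert-butyl enoate should not take part.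

**Step 11.** The hydride may discriminate the two esters incompletely, reducing some tert-butyl ester to the diol or leaving methyl ester unreduced, because the selectivity is only kinetic. The fallback replaces kinetic hydride selectivity by hydrolytic differentiation. It sets out from 15. LiOH in THF–H2O saponifies only the methyl ester to (3R,5R,7S,9S)-11-tert-butoxy-3,5,7,9-tetramethyl-11-oxoundecanoic acid F12. BH3·SMe2 then reduces the carboxylic acid, but not the tert-butyl ester, and returns the route at 16.

**Step 15.** The ω-chloroalkyl Grignard reagent may destroy itself by cyclisation or self-coupling, or it may reduce or eliminate the tosylate instead of substituting it, since the coupling is slower than either of these processes when the copper catalyst dies. The fallback forms the same C6'–C7' bond by palladium-catalysed alkyl–alkyl Suzuki–Miyaura coupling, in which the nucleophile is a stable organoborane. It sets out from 18. CBr4 and PPh3 give (3S,5S,7S,9S)-1-bromo-3,5,7,9-tetramethylundecane F13. Hydroboration of 5-chloropent-1-ene with 9-borabicyclo[3.3.1]nonane gives 9-(5-chloropentyl)-9-borabicyclo[3.3.1]nonane F14. Coupling of the two with Pd(OAc)2, PCy3 and K3PO4·H2O in THF at rt, where the bromide should react and the chloride should not, returns the route at 22.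

## Further compounds

F1 | step 10 | methyl (3R,5S,7S)-8-acetoxy-3,5,7-trimethyloctanoate | COC(=O)C[C@H](C)C[C@H](C)C[C@H](C)COC(C)=O
F2 | step 10 | methyl (3R,5S,7S)-8-hydroxy-3,5,7-trimethyloctanoate | COC(=O)C[C@H](C)C[C@H](C)C[C@H](C)CO
F3 | step 10 | methyl (3R,5S,7S)-8-iodo-3,5,7-trimethyloctanoate | COC(=O)C[C@H](C)C[C@H](C)C[C@H](C)CI
F4 | step 10 | [(2S,4S,6R)-8-methoxy-2,4,6-trimethyl-8-oxooctyl]zinc iodide | COC(=O)C[C@H](C)C[C@H](C)C[C@H](C)C[Zn]I
F5 | step 10 | 1-tert-butyl 11-methyl (2E,5S,7R,9R)-5,7,9-trimethylundec-2-enedioate | COC(=O)C[C@H](C)C[C@H](C)C[C@H](C)C/C=C/C(=O)OC(C)(C)C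
F6 | step 10 | methyl (3R,5R,7S,9S)-11-tert-butoxy-3,5,7,9-tetramethyl-11-[(trimethylsilyl)oxy]undec-10-enoate | COC(=O)C[C@H](C)C[C@H](C)C[C@H](C)C[C@H](C)C=C(OC(C)(C)C)O[Si](C)(C)C
F7 | step 9 | (2S,4S)-2,4-dimethylhept-6-en-1-yl acetate | C=CC[C@H](C)C[C@H](C)COC(C)=O
F8 | step 9 | (2S,4S)-2,4-dimethylhept-6-en-1-ol | C=CC[C@H](C)C[C@H](C)CO
F9 | step 9 | (4S,6S)-7-iodo-4,6-dimethylhept-1-ene | C=CC[C@H](C)C[C@H](C)CI
F10 | step 9 | [(2S,4S)-2,4-dimethylhept-6-en-1-yl]zinc iodide | C=CC[C@H](C)C[C@H](C)C[Zn]I
F11 | step 9 | tert-butyl (2E,5S,7S)-5,7-dimethyldeca-2,9-dienoate | C=CC[C@H](C)C[C@H](C)C/C=C/C(=O)OC(C)(C)C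
F12 | step 11 | (3R,5R,7S,9S)-11-tert-butoxy-3,5,7,9-tetramethyl-11-oxoundecanoic acid | OC(=O)C[C@H](C)C[C@H](C)C[C@H](C)C[C@H](C)CC(=O)OC(C)(C)C
F13 | step 15 | (3S,5S,7S,9S)-1-bromo-3,5,7,9-tetramethylundecane | CC[C@H](C)C[C@H](C)C[C@H](C)C[C@H](C)CCBr
F14 | step 15 | 9-(5-chloropentyl)-9-borabicyclo[3.3.1]nonane | ClCCCCCB1C2CCCC1CCC2
A1 | alternative 1 | 2-methoxy-5-methyl-6-[(9R,11R,13S,15S)-9,11,13,15-tetramethylheptadecyl]benzene-1,4-diol | CC[C@H](C)C[C@H](C)C[C@H](C)C[C@H](C)CCCCCCCCc1c(C)c(O)cc(OC)c1O
A2 | alternative 1 | (12R,14R,16S,18S)-3-bromo-12,14,16,18-tetramethylicos-2-ene | CC[C@H](C)C[C@H](C)C[C@H](C)C[C@H](C)CCCCCCCCC(Br)=CC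
A3 | alternative 1 | 3-methoxycyclobut-3-ene-1,2-dione | COC1=CC(=O)C1=O
A4 | alternative 2 | (2S,4S,6S,8S)-2,4,6,8-tetramethyldecan-1-ol | CC[C@H](C)C[C@H](C)C[C@H](C)C[C@H](C)CO
A5 | alternative 2 | diethylzinc | CC[Zn]CC
A6 | alternative 2 | propene | CC=C
A7 | alternative 3 | trans-3,4,4-trimethoxy-6-methyl-5-[(9R,11R,13S,15S)-9,11,13,15-tetramethylheptadecyl]cyclohex-2-en-1-one | CC[C@H](C)C[C@H](C)C[C@H](C)C[C@H](C)CCCCCCCCC1C(C)C(=O)C=C(OC)C1(OC)OC
A8 | alternative 3 | 3,4,4-trimethoxycyclohexa-2,5-dien-1-one | COC1=CC(=O)C=CC1(OC)OC
A9 | alternative 3 | (9R,11R,13S,15S)-1-bromo-9,11,13,15-tetramethylheptadecane | CC[C@H](C)C[C@H](C)C[C@H](C)C[C@H](C)CCCCCCCCBr
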